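## Retrosynthetic overview

1. The furanone is made last: AuCl3-catalysed transannular heterocyclisation/1,2-methyl shift of a ten-membered 2-hydroxy-2-alkynyl ketone (C10=O, C1(OH)(CH3), C2≡C3) moves CH3 from C1 to C10 and relays the C1 stereocentre to C10.
2. That macrocycle comes from an intramolecular CrCl2 Barbier allylation/lactonisation (C6–C7 bond) of an acyclic (Z)-enynal carrying a 2-(bromomethyl)enoate.
3. The chain comes from a boron aldol (C8–C9) of a methyl ketone with methyl (2Z)-2-(bromomethyl)-4-oxobut-2-enoate (from 2,2-dimethoxyacetaldehyde and methyl acrylate), then methacrylation.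
4. The methyl ketone comes from an enantioselective mono-alkynylation of butane-2,3-dione (new method; C1–C2 bond and C1 stereocentre) with a terminal (Z)-enyne.
5. The enyne comes from but-2-yne-1,4-diol and ethynylmagnesium bromide. Ring order: ten-membered carbocycle, then γ-lactone (same step), then furanone.

Conventions and assumption (one line): locants C1–C15 are germacrane locants of the target (C1 furanone C=O, C2=C3, C4=C5 with C15H2OAc on C4, C6 lactone CH–O, C7, C8 CH–O-methacrylate, C9H2, C10 quaternary with C14H3, C11=C13H2, C12 lactone C=O); Phebox-iPr = 2,6-bis(4-isopropyl-4,5-dihydro-1,3-oxazol-2-yl)phenyl; the antipode of the Phebox ligand (step 5) is assumed to be the one that gives 1R, to be confirmed on the first run and exchanged if the sense is opposite; step 8 is written for the Ipc2BCl antipode that gives 8S, with the sense checked on the first run.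

## Route

Step 1
Reactants: 1 but-2-yne-1,4-diol
Product: 2 (2Z)-2-iodobut-2-ene-1,4-diol
Conditions: NaAlH2(OCH2CH2OMe)2, THF, 0 → 25 °C; then I2, −78 °C
Reagents that add atoms: iodine, II
Why: Directed trans-hydroalumination of the propargylic diol through a five-membered alkoxyaluminate, then iodinolysis of the C–Al bond with retention (hydroalumination–iodination), gives only the Z iodide with iodine cis to the remote CH2OH, which is the C3/C6-cis geometry of the target C4=C5 bond.

Step 2
Reactants: 2 (2Z)-2-iodobut-2-ene-1,4-diol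
Product: 3 (2Z)-4-[(tert-butyldimethylsilyl)oxy]-2-iodobut-2-en-1-ol
Conditions: TBSCl (1.0 equiv), imidazole, CH2Cl2, −20 °C
Reagents that add atoms: tert-butyldimethylsilyl chloride, CC(C)(C)[Si](C)(C)Cl
Why: Kinetic mono-silylation favours the hydroxymethyl on the CH= carbon (future C6), which is less hindered and less inductively deactivated than the one on the C–I carbon; the minor regioisomer and bis-ether are removed by chromatography.

Step 3
Reactants: 3 (2Z)-4-[(tert-butyldimethylsilyl)oxy]-2-iodobut-2-en-1-ol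
Product: 4 (2Z)-4-[(tert-butyldimethylsilyl)oxy]-2-iodobut-2-en-1-yl acetate
Conditions: Ac2O, pyridine, DMAP (cat.), CH2Cl2, 0 °C
Reagents that add atoms: acetic anhydride, CC(=O)OC(C)=O
Why: Standard DMAP-catalysed acylation of the remaining primary alcohol installs the C15 acetate, which is carried unchanged to the target.

Step 4
Reactants: 4 (2Z)-4-[(tert-butyldimethylsilyl)oxy]-2-iodobut-2-en-1-yl acetate; 5 ethynylmagnesium bromide
Product: 7 (2E)-4-[(tert-butyldimethylsilyl)oxy]-2-ethynylbut-2-en-1-yl acetate, via ethynylzinc bromide 6 (not isolated)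
Conditions: 5, ZnBr2, THF, 0 °C; then 4, Pd(PPh3)4 (5 mol%), THF, 0 → 25 °C
Reagents that add atoms: none
Why: Negishi coupling: zerovalent palladium inserts into the vinyl C–I bond much faster than it ionises the allylic acetate, and transmetalation from the ester-tolerant ethynylzinc bromide gives the terminal enyne with retention of alkene geometry.

Step 5
Reactants: 7 (2E)-4-[(tert-butyldimethylsilyl)oxy]-2-ethynylbut-2-en-1-yl acetate; 8 butane-2,3-dione
Product: 10 (2E)-4-[(tert-butyldimethylsilyl)oxy]-2-[(3R)-3-methyl-4-oxo-3-[(triethylsilyl)oxy]pent-1-yn-1-yl]but-2-en-1-yl acetate, via ketol 9 (not isolated)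
Conditions: 8 (3 equiv), Rh(OAc)2(H2O)(Phebox-iPr) (3 mol%), Et2O, 25 °C; evaporate; TESOTf, 2,6-lutidine, CH2Cl2, −78 → 0 °C
Reagents that add atoms: triethylsilyl trifluoromethanesulfonate, CC[Si](CC)(CC)OS(=O)(=O)C(F)(F)F
Why: Proposed new method: enantioselective mono-alkynylation of a symmetrical, enolisable dialkyl 1,2-diketone, in which acetate-assisted C–H metalation of the enyne gives a trivalent rhodium acetylide inside the chiral pincer pocket, one highly electrophilic diketone carbonyl inserts face-selectively into the Rh–C bond to set C1 as R, protonolysis by the next alkyne turns the catalyst over without external base (so no diketone self-aldol), and the hindered, deactivated ketol does not add a second alkyne; the closest known reaction type is the Phebox–rhodium-catalysed direct enantioselective alkynylation of α-keto esters and trifluoromethyl ketones, and the crude ketol is silylated in the same flask for the aldol.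

Step 6
Reactants: 11 2,2-dimethoxyacetaldehyde (60% aqueous solution); 12 methyl acrylate
Product: 13 methyl 3-hydroxy-4,4-dimethoxy-2-methylidenebutanoate (racemic)
Conditions: 12 (3 equiv), DABCO (0.5 equiv), 1,4-dioxane/H2O, 25 °C
Reagents that add atoms: none
Why: Morita–Baylis–Hillman reaction: the unhindered, electron-poor glyoxal mono-acetal is a fast acceptor for the DABCO–acrylate zwitterion in aqueous medium, and the racemic carbinol centre is destroyed in the next step.

Step 7
Reactants: 13 methyl 3-hydroxy-4,4-dimethoxy-2-methylidenebutanoate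
Product: 15 methyl (2Z)-2-(bromomethyl)-4-oxobut-2-enoate, via bromo acetal 14 (not isolated)
Conditions: NBS, Me2S, CH2Cl2, 0 → 25 °C; then TFA/H2O (9:1), 0 → 25 °C
Reagents that add atoms: N-bromosuccinimide, O=C1CCC(=O)N1Br; water, O
Why: Corey–Kim-type activation of the allylic alcohol and SN2′ attack of bromide give the thermodynamically preferred (Z)-2-(bromomethyl)enoate (β-substituent cis to CH2Br), and aqueous acid then hydrolyses the dimethyl acetal to the enal, which is used at once.

Step 8
Reactants: 10 (2E)-4-[(tert-butyldimethylsilyl)oxy]-2-[(3R)-3-methyl-4-oxo-3-[(triethylsilyl)oxy]pent-1-yn-1-yl]but-2-en-1-yl acetate; 15 methyl (2Z)-2-(bromomethyl)-4-oxobut-2-enoate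
Product: 16 methyl (2Z,4S,7R,10E)-10-(acetoxymethyl)-2-(bromomethyl)-12-[(tert-butyldimethylsilyl)oxy]-4-hydroxy-7-methyl-6-oxo-7-[(triethylsilyl)oxy]dodeca-2,10-dien-8-ynoate
Conditions: Ipc2BCl (1.5 equiv) of the handedness that delivers 8S, iPr2NEt (1.4 equiv), Et2O, 0 °C; 15, −78 → −20 °C; MeOH, pH 7 buffer, 30% H2O2, 0 °C
Reagents that add atoms: none
Why: Diisopinocampheylboron enolate aldol of a methyl ketone: only the CH3 side can enolise (C1 is quaternary), the cyclic transition state of the chiral boron enolate directs attack on the si face of the enal to give 8S (the minor 8R diastereomer is separable because C1 is already fixed), and the boron enolate reacts only at the aldehyde and not at the allylic bromide or enoate.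

Step 9
Reactants: 16 (the aldol adduct named in step 8)
Product: 17 methyl (2Z,4S,7R,10E)-10-(acetoxymethyl)-2-(bromomethyl)-12-[(tert-butyldimethylsilyl)oxy]-7-methyl-4-[(2-methylprop-2-enoyl)oxy]-6-oxo-7-[(triethylsilyl)oxy]dodeca-2,10-dien-8-ynoate
Conditions: methacryloyl chloride, iPr2NEt, CH2Cl2, −20 → 0 °C
Reagents that add atoms: methacryloyl chloride, C=C(C)C(Cl)=O
Why: Acylation of the secondary C8 alcohol with the acid chloride and a non-nucleophilic amine (no DMAP, which would quaternise the allylic bromide) installs the methacrylate early, so that only O6 can lactonise later.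

Step 10
Reactants: 17 (the methacrylate named in step 9)
Product: 18 methyl (2Z,4S,7R,10E)-10-(acetoxymethyl)-2-(bromomethyl)-7,12-dihydroxy-7-methyl-4-[(2-methylprop-2-enoyl)oxy]-6-oxododeca-2,10-dien-8-ynoate
Conditions: 48% aq. HF, MeCN, 0 °C
Reagents that add atoms: none
Why: Acidic fluoride desilylation removes the primary TBS and tertiary TES ethers, while the esters, the allylic bromide and the β-acyloxy ketone are inert to aqueous HF.

Step 11
Reactants: 18 (the diol named in step 10)
Product: 19 methyl (2Z,4S,7R,10E)-10-(acetoxymethyl)-2-(bromomethyl)-7-hydroxy-7-methyl-4-[(2-methylprop-2-enoyl)oxy]-6,12-dioxododeca-2,10-dien-8-ynoate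
Conditions: activated MnO2 (20 equiv), CH2Cl2, 25 °C
Reagents that add atoms: none
Why: Heterogeneous MnO2 oxidation is selective for the primary allylic alcohol, leaves the tertiary ketol untouched and keeps the C3/C6-cis enal geometry under neutral conditions.

Step 12
Reactants: 19 (the enynal named in step 11)
Product: 21 (1R,4E,6R,7R,8S)-15-acetoxy-1-hydroxy-8-(methacryloyloxy)-10-oxo-14(10→1)-abeo-germacra-4,11(13)-dien-2-yn-6,12-olide (ten-membered ring; C1 bears OH and CH3; C3 cis to C6 across C4=C5), via hydroxy ester 20 (not isolated)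
Conditions: CrCl2 (8 equiv), THF, 25 °C, slow addition of 19 (final 2 mM); aq. NH4Cl
Reagents that add atoms: none
Why: Intramolecular Barbier (Nozaki–Hiyama-type) allylation: the allylchromium formed from the bromide and two CrCl2 attacks the aldehyde from C7 with allyl transposition through a six-membered chair transition state, closing the ten-membered ring with the 6,7-anti relationship (6R,7R) under 1,2-induction from the C8 ester and chemoselectively over the ketone, after which the trivalent chromium alkoxide closes the trans γ-lactone on the methyl ester.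

Step 13
Reactants: 21 (the macrocyclic ketol lactone named in step 12)
Product: 22 (4Z,6R,7R,8S,10R)-15-acetoxy-8-(methacryloyloxy)-1-oxo-3,10-epoxygermacra-2,4,11(13)-trien-6,12-olide (target CNP0179932.1)
Conditions: AuCl3 (5 mol%), CH2Cl2, 25 °C
Reagents that add atoms: none
Why: Gold-catalysed heterocyclisation/1,2-alkyl shift of a 2-hydroxy-2-alkynyl ketone: 5-endo attack of the C10 carbonyl oxygen on the AuCl3-activated C2≡C3 gives a cyclic oxocarbenium ion, the C1 methyl migrates suprafacially to C10 (α-ketol-type 1,2-shift) as C1 becomes the ketone, and protodeauration gives the 3(2H)-furanone, so that 1R is relayed to 10R with release of the strain of the cyclic enyne.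

## Compound list

1 | but-2-yne-1,4-diol | OCC#CCO | starting material
2 | (2Z)-2-iodobut-2-ene-1,4-diol | I/C(CO)=C\CO | intermediate
3 | (2Z)-4-[(tert-butyldimethylsilyl)oxy]-2-iodobut-2-en-1-ol | I/C(CO)=C\CO[Si](C)(C)C(C)(C)C | intermediate
4 | (2Z)-4-[(tert-butyldimethylsilyl)oxy]-2-iodobut-2-en-1-yl acetate | I/C(COC(C)=O)=C\CO[Si](C)(C)C(C)(C)C | intermediate
5 | ethynylmagnesium bromide | C#C[Mg]Br | starting material
6 | ethynylzinc bromide | C#C[Zn]Br | intermediate
7 | (2E)-4-[(tert-butyldimethylsilyl)oxy]-2-ethynylbut-2-en-1-yl acetate | C#C/C(COC(C)=O)=C\CO[Si](C)(C)C(C)(C)C | intermediate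
8 | butane-2,3-dione | CC(=O)C(C)=O | starting material
9 | (2E)-4-[(tert-butyldimethylsilyl)oxy]-2-[(3R)-3-hydroxy-3-methyl-4-oxopent-1-yn-1-yl]but-2-en-1-yl acetate | CC(=O)[C@](C)(O)C#C/C(COC(C)=O)=C\CO[Si](C)(C)C(C)(C)C | intermediate
10 | (2E)-4-[(tert-butyldimethylsilyl)oxy]-2-[(3R)-3-methyl-4-oxo-3-[(triethylsilyl)oxy]pent-1-yn-1-yl]but-2-en-1-yl acetate | CC(=O)[C@](C)(O[Si](CC)(CC)CC)C#C/C(COC(C)=O)=C\CO[Si](C)(C)C(C)(C)C | intermediate
11 | 2,2-dimethoxyacetaldehyde | COC(OC)C=O | starting material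
12 | methyl acrylate | C=CC(=O)OC | starting material
13 | methyl 3-hydroxy-4,4-dimethoxy-2-methylidenebutanoate (racemic) | COC(OC)C(O)C(=C)C(=O)OC | intermediate
14 | methyl (2Z)-2-(bromomethyl)-4,4-dimethoxybut-2-enoate | COC(OC)/C=C(\CBr)C(=O)OC | intermediate
15 | methyl (2Z)-2-(bromomethyl)-4-oxobut-2-enoate | O=C/C=C(\CBr)C(=O)OC | intermediate
16 | methyl (2Z,4S,7R,10E)-10-(acetoxymethyl)-2-(bromomethyl)-12-[(tert-butyldimethylsilyl)oxy]-4-hydroxy-7-methyl-6-oxo-7-[(triethylsilyl)oxy]dodeca-2,10-dien-8-ynoate | O[C@H](/C=C(\CBr)C(=O)OC)CC(=O)[C@](C)(O[Si](CC)(CC)CC)C#C/C(COC(C)=O)=C\CO[Si](C)(C)C(C)(C)C | intermediate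
17 | methyl (2Z,4S,7R,10E)-10-(acetoxymethyl)-2-(bromomethyl)-12-[(tert-butyldimethylsilyl)oxy]-7-methyl-4-[(2-methylprop-2-enoyl)oxy]-6-oxo-7-[(triethylsilyl)oxy]dodeca-2,10-dien-8-ynoate | C=C(C)C(=O)O[C@H](/C=C(\CBr)C(=O)OC)CC(=O)[C@](C)(O[Si](CC)(CC)CC)C#C/C(COC(C)=O)=C\CO[Si](C)(C)C(C)(C)C | intermediate
18 | methyl (2Z,4S,7R,10E)-10-(acetoxymethyl)-2-(bromomethyl)-7,12-dihydroxy-7-methyl-4-[(2-methylprop-2-enoyl)oxy]-6-oxododeca-2,10-dien-8-ynoate | C=C(C)C(=O)O[C@H](/C=C(\CBr)C(=O)OC)CC(=O)[C@](C)(O)C#C/C(COC(C)=O)=C\CO | intermediate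
19 | methyl (2Z,4S,7R,10E)-10-(acetoxymethyl)-2-(bromomethyl)-7-hydroxy-7-methyl-4-[(2-methylprop-2-enoyl)oxy]-6,12-dioxododeca-2,10-dien-8-ynoate | C=C(C)C(=O)O[C@H](/C=C(\CBr)C(=O)OC)CC(=O)[C@](C)(O)C#C/C(COC(C)=O)=C\C=O | intermediate
20 | methyl (1R,4E,6R,7S,8S)-15-acetoxy-1,6-dihydroxy-8-(methacryloyloxy)-10-oxo-14(10→1)-abeo-germacra-4,11(13)-dien-2-yn-12-oate (ten-membered ring closed, C6–OH and C12 methyl ester not yet lactonised) | C=C(C)C(=O)O[C@H]1CC(=O)[C@](C)(O)C#C/C(COC(C)=O)=C\[C@@H](O)[C@@H]1C(=C)C(=O)OC | intermediate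
21 | (1R,4E,6R,7R,8S)-15-acetoxy-1-hydroxy-8-(methacryloyloxy)-10-oxo-14(10→1)-abeo-germacra-4,11(13)-dien-2-yn-6,12-olide | C=C(C)C(=O)O[C@H]1CC(=O)[C@](C)(O)C#C/C(COC(C)=O)=C\[C@H]2OC(=O)C(=C)[C@H]12 | intermediate
22 | (4Z,6R,7R,8S,10R)-15-acetoxy-8-(methacryloyloxy)-1-oxo-3,10-epoxygermacra-2,4,11(13)-trien-6,12-olide (CNP0179932.1) | C=C(C)C(=O)O[C@H]1C[C@@]2(C)OC(=CC2=O)/C(COC(C)=O)=C\[C@H]2OC(=O)C(=C)[C@H]12 | target

## Step count and risks

Total step count: 13. Longest linear sequence: 11 (steps 1–5 and 8–13; steps 6–7 are a two-step branch).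

Three steps most likely to fail:

Step 5 (the proposed new method). Butane-2,3-dione may give low face selectivity or conversion, or the adduct may revert. The fallback uses known chemistry, sets out from 4 and comes back at 9. Ethyl pyruvate and trimethylsilylacetylene are joined by the established enantioselective zinc- or rhodium-catalysed alkynylation of α-keto esters to give ethyl (2R)-2-hydroxy-2-methyl-4-(trimethylsilyl)but-3-ynoate F1. MeNH(OMe)·HCl/iPrMgCl converts it into the Weinreb amide (2R)-2-hydroxy-N-methoxy-N,2-dimethyl-4-(trimethylsilyl)but-3-ynamide F2. MeMgBr gives (3R)-3-hydroxy-3-methyl-5-(trimethylsilyl)pent-4-yn-2-one F3, and K2CO3/MeOH gives (3R)-3-hydroxy-3-methylpent-4-yn-2-one F4. Sonogashira coupling of F4 with 4 (PdCl2(PPh3)2, CuI, Et3N) gives ketol 9, which is silylated to 10 as in step 5. This detour also supplies authentic (R)-material for assigning the sense of the new reaction.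

Step 8. The bromo-enal 15 is sensitive, residual amine can attack the allylic bromide, and reagent control with a methyl ketone may give a modest diastereomer ratio. The fallback sets out from 10 and comes back at 16. TMSOTf/Et3N converts 10 into the silyl enol ether (2E)-4-[(tert-butyldimethylsilyl)oxy]-2-[(3R)-3-methyl-3-[(triethylsilyl)oxy]-4-[(trimethylsilyl)oxy]pent-4-en-1-yn-1-yl]but-2-en-1-yl acetate F5. A Mukaiyama aldol with 15 under a tartrate-derived chiral (acyloxy)borane catalyst in EtCN at −78 °C (open transition state, no amine and no boron enolate in the C–C bond-forming step) gives the C8 trimethylsilyl ether of the aldol F6. Dilute acid work-up returns 16.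

Step 12. The ten-membered ring contains a cyclic 1,3-enyne, so cyclisation may lose to oligomerisation, and the C6/C7 configuration rests on substrate control. The fallback sets out from 18 and comes back at 22; it forms the furanone before the ring closure. TBSOTf/2,6-lutidine at −78 °C re-silylates only the primary alcohol of 18 to give the C6 silyl ether ketol F7. AuCl3 then effects the cyclisation/1,2-methyl shift on this acyclic ketol, where the protected C6 oxygen cannot attack the alkyne, to give the acyclic 10R furanone silyl ether F8. Aqueous HF gives the furanone alcohol F9 and MnO2 the furanone aldehyde F10. CrCl2 under high dilution closes the ring on the alkyne-free, furanone-templated chain via the furanone hydroxy ester F11 and gives 22 directly. This order also removes the transannular demand from step 13.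

Further compounds

F1 | step 5 | ethyl (2R)-2-hydroxy-2-methyl-4-(trimethylsilyl)but-3-ynoate | CCOC(=O)[C@](C)(O)C#C[Si](C)(C)C
F2 | step 5 | (2R)-2-hydroxy-N-methoxy-N,2-dimethyl-4-(trimethylsilyl)but-3-ynamide | CON(C)C(=O)[C@](C)(O)C#C[Si](C)(C)C
F3 | step 5 | (3R)-3-hydroxy-3-methyl-5-(trimethylsilyl)pent-4-yn-2-one | CC(=O)[C@](C)(O)C#C[Si](C)(C)C
F4 | step 5 | (3R)-3-hydroxy-3-methylpent-4-yn-2-one | CC(=O)[C@](C)(O)C#C
F5 | step 8 | (2E)-4-[(tert-butyldimethylsilyl)oxy]-2-[(3R)-3-methyl-3-[(triethylsilyl)oxy]-4-[(trimethylsilyl)oxy]pent-4-en-1-yn-1-yl]but-2-en-1-yl acetate | C=C(O[Si](C)(C)C)[C@](C)(O[Si](CC)(CC)CC)C#C/C(COC(C)=O)=C\CO[Si](C)(C)C(C)(C)C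
F6 | step 8 | methyl (2Z,4S,7R,10E)-10-(acetoxymethyl)-2-(bromomethyl)-12-[(tert-butyldimethylsilyl)oxy]-7-methyl-6-oxo-7-[(triethylsilyl)oxy]-4-[(trimethylsilyl)oxy]dodeca-2,10-dien-8-ynoate | C[Si](C)(C)O[C@H](/C=C(\CBr)C(=O)OC)CC(=O)[C@](C)(O[Si](CC)(CC)CC)C#C/C(COC(C)=O)=C\CO[Si](C)(C)C(C)(C)C
F7 | step 12 | methyl (2Z,4S,7R,10E)-10-(acetoxymethyl)-2-(bromomethyl)-12-[(tert-butyldimethylsilyl)oxy]-7-hydroxy-7-methyl-4-[(2-methylprop-2-enoyl)oxy]-6-oxododeca-2,10-dien-8-ynoate | C=C(C)C(=O)O[C@H](/C=C(\CBr)C(=O)OC)CC(=O)[C@](C)(O)C#C/C(COC(C)=O)=C\CO[Si](C)(C)C(C)(C)C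
F8 | step 12 | methyl (2Z,4S)-5-[(2R)-5-{(2Z)-1-acetoxy-4-[(tert-butyldimethylsilyl)oxy]but-2-en-2-yl}-2-methyl-3-oxo-2,3-dihydrofuran-2-yl]-2-(bromomethyl)-4-[(2-methylprop-2-enoyl)oxy]pent-2-enoate | C=C(C)C(=O)O[C@H](/C=C(\CBr)C(=O)OC)C[C@@]1(C)OC(=CC1=O)/C(COC(C)=O)=C\CO[Si](C)(C)C(C)(C)C
F9 | step 12 | methyl (2Z,4S)-5-[(2R)-5-{(2Z)-1-acetoxy-4-hydroxybut-2-en-2-yl}-2-methyl-3-oxo-2,3-dihydrofuran-2-yl]-2-(bromomethyl)-4-[(2-methylprop-2-enoyl)oxy]pent-2-enoate | C=C(C)C(=O)O[C@H](/C=C(\CBr)C(=O)OC)C[C@@]1(C)OC(=CC1=O)/C(COC(C)=O)=C\CO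
F10 | step 12 | methyl (2Z,4S)-5-[(2R)-5-{(2Z)-1-acetoxy-4-oxobut-2-en-2-yl}-2-methyl-3-oxo-2,3-dihydrofuran-2-yl]-2-(bromomethyl)-4-[(2-methylprop-2-enoyl)oxy]pent-2-enoate | C=C(C)C(=O)O[C@H](/C=C(\CBr)C(=O)OC)C[C@@]1(C)OC(=CC1=O)/C(COC(C)=O)=C\C=O
F11 | step 12 | methyl (4Z,6R,7S,8S,10R)-15-acetoxy-6-hydroxy-8-(methacryloyloxy)-1-oxo-3,10-epoxygermacra-2,4,11(13)-trien-12-oate | C=C(C)C(=O)O[C@H]1C[C@@]2(C)OC(=CC2=O)/C(COC(C)=O)=C\[C@@H](O)[C@@H]1C(=C)C(=O)OC
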